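## Analysis of the target

The target (35) is a spirocycle in which a tropone is fused through its C3a–C8a bond to a 2,3-dihydrofuran (a cyclohepta[b]furan-7-one) whose C2 is also C1' of a cyclohexane. The tropone carries the methyl ester on C6 next to the carbonyl C7, methyl groups on C5 and C8 and its only hydrogen on C4, so that the ring oxygen O1 is the oxygen of a vinylogous ester (O1–C8a=C8–C7=O). The cyclohexane has four contiguous stereocentres, C6' (CH–CH3), C1' (spiro, bearing O1 and the furan CH2), C2' (quaternary, methyl and the propanoic acid chain) and C3' (CH bearing the 2-hydroxypropan-2-yl group), with the configuration 2S,2'R,3'S,6'R. The ether oxygen is cis to the acid chain and trans to both ring methyls and to the hydroxyisopropyl group; in the chair that keeps the carbinol group equatorial the oxygen is axial and the 2'- and 6'-methyls are syn-diaxial, so the C6' configuration is the less stable one, must be set kinetically and must never sit next to a carbonyl afterwards. Sensitive groups are the tropone and its vinylogous ester (nucleophiles, strong base, hydride), the tertiary alkyl–oxygen bond and the tertiary alcohol (acid), and one methyl ester beside one free acid. In any intermediate with a free C1' hydroxyl the propanoate carbonyl is five atoms away and invites δ-lactone formation. The synthesis is hard for three reasons: a fully regiodefined pentasubstituted tropone, an oxygenated quaternary spiro centre, and an all-carbon quaternary centre next to it. The strategy rests on the fact that C3', C2' and C1' are the β-carbon, α-carbon and carbonyl carbon of 2-methylcyclohex-2-en-1-one (1), whose methyl is the 2'-methyl, so that the bond from C3' to the carbinol carbon and the bond from C2' to the acid chain can be made in one conjugate addition–enolate trapping.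

## Retrosynthetic reasoning

**35 ⇒ 34 ⇒ 33 (acid and silyl ethers).** The acid is taken back to the primary alcohol 34 and both hydroxyls to the silyl ethers of 33. A carboxylic ester on this chain would lactonise onto the C1' alkoxide 21 needed later and would not survive the dissolving-metal reduction. The forward steps are a fluoride desilylation and a selective oxidation of the primary alcohol beside the tertiary one.

**33 ⇒ 32 ⇒ 31 ⇒ 29 ⇒ 28 (one ring carbon out of the tropone).** The bond C6–CO2Me and the ring bonds C6–C5 and C6–C7 are cut, which contracts the tropone to the benzenoid 28. This carbon is chosen because the two ring oxygens of 33 are 1,3-related with the C8 methyl between them, the pattern of a meta-dialkoxy arene. Birch reduction of 28 can then only give the diene 29 with both oxygens on enol ether carbons. A dihalocarbene carbon enters between the methoxy-bearing and the methyl-bearing carbon, and the methoxy carbon becomes the carbonyl, so ether oxygen and carbonyl oxygen cannot be confused. Coupling a preformed seven-membered ring in place of the arene 20 was rejected: no suitably substituted building block is commercial, and a diazo group conjugated to its polyene could close to a pyrazole. The forward reactions must reduce the arene, expand the ring with retention of one bromine (31), dehydrogenate (32) and carbonylate (33).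

**28 ⇒ 25 ⇒ 24 ⇒ 22 ⇒ 16 + 20 (dihydrofuran).** The bond C3–C2 (spiro) and the aryl–oxygen bond are cut. A carbon nucleophile adding to a carbonyl group at C1' would come from the face away from the axial 2'-methyl and would leave the oxygen on the wrong side. Instead the oxygen is set first as the secondary alcohol 16 and arylated on oxygen with the fluoronitrile 20 to give 22. The carbon is then delivered by carbene insertion into the remaining C1'–H bond, which proceeds with retention. The nitrile activates the fluoride and afterwards becomes the carbene carbon via the aldehyde 24 and the sulfonylhydrazone 25.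

**16 ⇒ 14 (C1' and C6').** The C1'–O bond and the C6'–H bond are cut together to give the alkene 14. One syn hydroboration sets both centres, with the face chosen by the pseudoaxial methyl on the neighbouring quaternary carbon. The less stable syn-diaxial dimethyl arrangement is thereby made under kinetic control.

**14 ⇒ 13 ⇒ 11 ⇒ 10 ⇒ 9 ⇒ 7 ⇒ 5 (adjusting the ring and side chains).** The alkene 14 comes from the enol triflate 13 by reduction of its C–O bond. 13 goes back through the diol 11 and the tertiary alcohol 10 to the isopropenyl triflate 9, and 9 to the ketone 7. The 6'-methyl of 7 is cut back to an enolate alkylation of 5, whose stereochemistry is irrelevant because the carbon becomes sp2 in 9. The tertiary alcohol of 10 comes from the isopropenyl group by Markovnikov hydration, placed after triflation so that no ketone is present to form a bridged hemiketal. The ester is reduced (11) and both hydroxyls are silylated (13) before the triflate is removed.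

**5 ⇒ 1 + 2 + 3 (key disconnection).** The bond from C3' to the isopropenyl carbon and the bond from C2' to the chain CH2 are cut. This returns the commercial enone 1, the Grignard reagent 2 and the acrylate 3. The forward step must control the absolute configuration at the β-carbon and the relative configuration of the new quaternary centre.

**20 ⇒ 18 ⇒ 17 (arene).** The fluorine is cut back to a nitrile-directed ortho-metalation of 18, made by O-methylation of the commercial phenol 17. The two ortho positions are equivalent, so no regiochemical question arises.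

## Alternatives that were turned down

**Alternative 1:** The seven-membered ring and the dihydrofuran are opened together. The cuts are the bond between the CH2-bearing and the O-bearing ring carbon, and the bond between the methyl-bearing carbon next to the carbonyl and the carbonyl carbon itself. The forward step needs, in one molecule, an ynol ether on the spiro oxygen and a siloxy-substituted vinylcyclopropane attached through the CH2 group. [Rh(CO)2Cl]2 would open the cyclopropane and insert the tethered alkyne, giving the dihydrofuran-fused cycloheptadiene A1.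
- For it: two rings form in one neutral step, and the tether fixes the regiochemistry.
- Against it: A1 is still three operations from the tropone (desilylation, oxidation of the siloxy carbon, one dehydrogenation) and carries three stereocentres as mixtures. The substrate needs an ynol ether of a very hindered tertiary alcohol and a fully substituted alkyne, which is slow in this cycloaddition. The spiro carbinol must already exist with oxygen on the correct face, which simple addition to a carbonyl group at that carbon does not provide.
- Comparison: A1 reaches the bicyclic skeleton in fewer steps than the chosen endgame, and on that point it is stronger. The chosen strategy offers instead a spiro centre set by a stereospecific insertion and a sequence made only of reaction types with close precedent.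

**Alternative 2:** The two ring bonds flanking the three-carbon ketone unit are cut: from the methyl-bearing α-carbon to the O-bearing ring carbon, and from the ester-bearing carbon to the methyl-bearing ring carbon. This leaves a three-carbon oxyallyl unit, drawn from the dibromo keto ester A2 (methyl 2,4-dibromo-3-oxopentanoate), and a 2,4-disubstituted furan ring hung on the silylated spiro carbinol. A zinc–copper couple would turn A2 into the cation, which adds across the furan to give the oxa-bridged cycloheptenone A3. Bridge opening, oxidation to the tropone level and closure of the vinylogous ester by the tertiary alcohol would follow.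
- For it: all seven ring carbons and every substituent arrive at once, and the tethered alcohol decides which oxygen becomes the ether.
- Against it: an oxyallyl cation with an ester substituent is destabilised, and A2 is easily reduced with loss of both bromines before the cation meets the furan. An unsymmetrical cation and an unsymmetrical furan can combine in two orientations with little bias. A3 has four new stereocentres as mixtures and is several steps from the tropone. The furan must be built, and the spiro carbinol again has to come from addition to a hindered carbonyl group.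
- Comparison: A3 is more convergent in ring carbons. The chosen route is longer at the troponoid, but its regiochemistry is fixed by the substitution pattern of a benzene ring and not by the orientation of a cycloaddition.

**Alternative 3:** The bond between the ring CH and the neighbouring methyl-bearing carbon is cut, which takes the CH out of the ring and leaves a hexasubstituted benzenoid. In the forward direction this phenol is dearomatised by C-dichloromethylation to a cyclohexadienone. Bu3SnH with AIBN would then give a chloromethyl radical, which adds to the adjacent ester-activated enone carbon, reopens (a net 1,2-vinyl shift) and loses chlorine to give the protected target A4.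
- For it: the expansion is one step, arrives at the tropone oxidation level, and has the ester in place from the start. Here it is clearly stronger than the chosen endgame, which needs four operations for the same change.
- Against it: the dearomatisation needs C-dichloromethylation of a hexasubstituted phenol at a carbon next to the spiro CH2, normally a minor pathway under strongly basic conditions that endanger the methyl ester. The radical can close on either flanking sp2 carbon, and the wrong one leads to an isomer of A4. Simple reduction of the radical competes.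
- Comparison: the chosen route also uses a benzenoid stand-in, but the carbon enters at a position dictated by the anisole oxygen, which gives regiochemical certainty at the price of steps. All three alternatives spend their key step on the troponoid and leave the four contiguous stereocentres of the carbocycle open. The chosen strategy solves two of them and both side chains in its first step.

Key step: step 1

Assumption: the phosphoramidite enantiomer is the one whose copper complex transfers the alkenyl group to the enone face that gives the (R)-configured β-carbon of 4; the antipodal ligand would give the mirror-image series.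

Abbreviations in names: TBSO = tert-butyldimethylsilyloxy, TESO = triethylsilyloxy, triflate = trifluoromethanesulfonate, Ts = 4-methylbenzenesulfonyl.

## Route

Step 1
Reactants: 1 2-methylcyclohex-2-en-1-one; 2 isopropenylmagnesium bromide; 3 tert-butyl acrylate
Product: 5 tert-butyl 3-[(1R,6R)-1-methyl-2-oxo-6-(prop-1-en-2-yl)cyclohexyl]propanoate, via magnesium enolate 4 (not isolated)
Conditions: copper thiophene-2-carboxylate (CuTC, 5 mol%), BINOL-derived bis(1-phenylethyl)amine phosphoramidite (10 mol%), Et2O, −78 °C, slow addition of 2 (1.2 equiv); then DMPU, 3 (1.5 equiv), −78 → −30 °C; aq. NH4Cl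
Reagents that add atoms: none
Why: The monovalent copper–phosphoramidite complex is transmetalated by 2 to an alkenylcuprate, which binds the magnesium-activated enone, adds oxidatively to the β-carbon (trivalent copper) and eliminates reductively to give the C–C bond and the magnesium enolate 4. The closest known reaction type is the copper-catalysed asymmetric conjugate addition of Grignard reagents to 2-substituted cyclohexenones with trapping of the magnesium enolate by a carbon electrophile. No ring is closed. The β-stereocentre is set by the chiral ligand, which selects the enone face for alkenyl transfer. The quaternary centre is set by the substrate: the isopropenyl group next to the enolate carbon sits pseudoaxial to avoid the 2-methyl group and shields its own face, so 3 adds anti and the chain ends trans to isopropenyl and the methyl cis. The step needs 1,4- over 1,2-addition (catalytic copper, low temperature, slow addition of 2), reaction of the regiodefined enolate before it equilibrates (it is formed only at the methyl-bearing carbon and kept cold) and a single Michael addition (bulky tert-butyl ester, small excess of 3, cold quench).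

Step 2
Reactants: 5 tert-butyl 3-[(1R,6R)-1-methyl-2-oxo-6-(prop-1-en-2-yl)cyclohexyl]propanoate
Product: 7 tert-butyl 3-[(1R,3RS,6R)-1,3-dimethyl-2-oxo-6-(prop-1-en-2-yl)cyclohexyl]propanoate (both C3 epimers), via lithium enolate 6 (not isolated)
Conditions: LiN(iPr)2 (1.05 equiv), THF, −78 °C; MeI (3 equiv), −78 → −20 °C
Reagents that add atoms: iodomethane, CI
Why: Enolate alkylation; the ketone can enolise only toward its methylene carbon because the other α-carbon is quaternary, and it is deprotonated faster than the tert-butyl ester. The new stereocentre is left as a mixture because this carbon becomes sp2 in step 3.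

Step 3
Reactants: 7 tert-butyl 3-[(1R,3RS,6R)-1,3-dimethyl-2-oxo-6-(prop-1-en-2-yl)cyclohexyl]propanoate
Product: 9 tert-butyl 3-[(1R,6R)-1,3-dimethyl-6-(prop-1-en-2-yl)-2-(trifluoromethylsulfonyloxy)cyclohex-2-en-1-yl]propanoate, via potassium enolate 8 (not isolated)
Conditions: KN(SiMe3)2 (1.2 equiv), THF, −78 °C; PhNTf2 (1.3 equiv), −78 → 0 °C
Reagents that add atoms: N-phenylbis(trifluoromethanesulfonimide), O=S(=O)(N(c1ccccc1)S(=O)(=O)C(F)(F)F)C(F)(F)F
Why: Enol triflate formation; only one α-hydrogen is left, so the double bond is fixed between the former carbonyl carbon and the methyl-bearing carbon, and the hard potassium enolate is sulfonylated on oxygen.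

Step 4
Reactants: 9 tert-butyl 3-[(1R,6R)-1,3-dimethyl-6-(prop-1-en-2-yl)-2-(trifluoromethylsulfonyloxy)cyclohex-2-en-1-yl]propanoate
Product: 10 tert-butyl 3-[(1R,6S)-6-(2-hydroxypropan-2-yl)-1,3-dimethyl-2-(trifluoromethylsulfonyloxy)cyclohex-2-en-1-yl]propanoate
Conditions: Co(acac)2 (20 mol%), PhSiH3 (2.5 equiv), O2 (1 atm), THF, 23 °C; aq. Na2S2O3
Reagents that add atoms: dioxygen, O=O
Why: Mukaiyama hydration; hydrogen-atom transfer from a cobalt hydride to the 1,1-disubstituted alkene gives the tertiary radical, which is trapped by O2 and reduced to the tertiary alcohol. The tetrasubstituted, electron-poor enol triflate alkene is not a substrate, and no ketone is present that could form a bridged hemiketal with the new hydroxyl.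

Step 5
Reactants: 10 tert-butyl 3-[(1R,6S)-6-(2-hydroxypropan-2-yl)-1,3-dimethyl-2-(trifluoromethylsulfonyloxy)cyclohex-2-en-1-yl]propanoate
Product: 11 (5S,6R)-5-(2-hydroxypropan-2-yl)-6-(3-hydroxypropyl)-2,6-dimethylcyclohex-1-en-1-yl triflate
Conditions: iBu2AlH (4 equiv), CH2Cl2, −78 → 0 °C; aq. potassium sodium tartrate
Reagents that add atoms: none
Why: Hydride reduction of the ester to the primary alcohol; the vinyl triflate is inert to the aluminium hydride at this temperature. The chain is reduced because an ester here would lactonise onto the C1 alkoxide of step 11 and would be reduced in step 15.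

Step 6
Reactants: 11 (5S,6R)-5-(2-hydroxypropan-2-yl)-6-(3-hydroxypropyl)-2,6-dimethylcyclohex-1-en-1-yl triflate
Product: 13 (5S,6R)-6-[3-(TBSO)propyl]-2,6-dimethyl-5-[2-(TESO)propan-2-yl]cyclohex-1-en-1-yl triflate, via primary TBS ether 12 (not isolated)
Conditions: TBSCl (1.1 equiv), imidazole, CH2Cl2, 0 °C; then 2,6-lutidine, TESOTf (1.5 equiv), −78 → 0 °C
Reagents that add atoms: tert-butyldimethylsilyl chloride, C[Si](C)(Cl)C(C)(C)C; triethylsilyl triflate, CC[Si](CC)(CC)OS(=O)(=O)C(F)(F)F
Why: Sequential silylation; the silyl chloride selects the primary hydroxyl and the silyl triflate then silylates the hindered tertiary one. Both ethers should tolerate base, hydride, dissolving metal and carbene conditions and are removed together by fluoride.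

Step 7
Reactants: 13 (5S,6R)-6-[3-(TBSO)propyl]-2,6-dimethyl-5-[2-(TESO)propan-2-yl]cyclohex-1-en-1-yl triflate
Product: 14 tert-butyl(dimethyl){3-[(1S,6S)-1,3-dimethyl-6-[2-(TESO)propan-2-yl]cyclohex-2-en-1-yl]propoxy}silane
Conditions: Pd(OAc)2 (5 mol%), PPh3 (10 mol%), HCO2H (3 equiv), Bu3N (4.5 equiv), DMF, 60 °C
Reagents that add atoms: none
Why: Palladium-catalysed formate reduction of an enol triflate; zerovalent palladium adds to the C–O bond, formate exchange and decarboxylation give a palladium hydride, and reductive elimination leaves hydrogen on the former carbonyl carbon. No stereocentre is touched.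

Step 8
Reactants: 14 tert-butyl(dimethyl){3-[(1S,6S)-1,3-dimethyl-6-[2-(TESO)propan-2-yl]cyclohex-2-en-1-yl]propoxy}silane
Product: 16 (1S,2R,3S,6R)-2-[3-(TBSO)propyl]-2,6-dimethyl-3-[2-(TESO)propan-2-yl]cyclohexan-1-ol, via alkylborane 15 (not isolated)
Conditions: BH3·THF (4 equiv), THF, 0 → 23 °C; then NaOH (3 M), H2O2 (30%), 0 → 23 °C
Reagents that add atoms: hydrogen peroxide, OO
Why: Hydroboration–oxidation; boron goes to the less substituted alkene carbon and adds syn from the face opposite the pseudoaxial methyl of the adjacent quaternary carbon (half-chair with the bulky silyloxyisopropyl group equatorial). Hydrogen at the methyl-bearing carbon and boron at C1 therefore enter cis to the silyloxypropyl chain, and oxidation with retention should give the axial alcohol with the ring methyl trans to it, setting C1 and C6 together.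

Step 9
Reactants: 17 4-hydroxy-3,5-dimethylbenzonitrile
Product: 18 4-methoxy-3,5-dimethylbenzonitrile
Conditions: MeI (1.5 equiv), K2CO3, acetone, 50 °C
Reagents that add atoms: iodomethane, CI
Why: Williamson ether synthesis on a phenoxide; the flanking methyl groups slow but do not prevent O-methylation.

Step 10
Reactants: 18 4-methoxy-3,5-dimethylbenzonitrile
Product: 20 2-fluoro-4-methoxy-3,5-dimethylbenzonitrile, via arylmagnesium chloride 19 (not isolated)
Conditions: TMPMgCl·LiCl (1.3 equiv), THF, 0 → 23 °C; then NFSI (1.5 equiv), CH2Cl2, 0 → 23 °C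
Reagents that add atoms: N-fluorobenzenesulfonimide, O=S(=O)(N(F)S(=O)(=O)c1ccccc1)c1ccccc1
Why: Nitrile-directed ortho-magnesiation followed by electrophilic fluorination of the arylmagnesium; the two positions ortho to the nitrile are equivalent, so only one product can form.

Step 11
Reactants: 16 (1S,2R,3S,6R)-2-[3-(TBSO)propyl]-2,6-dimethyl-3-[2-(TESO)propan-2-yl]cyclohexan-1-ol; 20 2-fluoro-4-methoxy-3,5-dimethylbenzonitrile
Product: 22 2-{[(1S,2R,3S,6R)-2-[3-(TBSO)propyl]-2,6-dimethyl-3-[2-(TESO)propan-2-yl]cyclohexyl]oxy}-4-methoxy-3,5-dimethylbenzonitrile, via potassium alkoxide 21 (not isolated)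
Conditions: KN(SiMe3)2 (1.05 equiv), THF, 0 °C; then 20 (1.3 equiv), DMF, 23 → 50 °C
Reagents that add atoms: none
Why: Nucleophilic aromatic substitution of a fluoride ortho to a nitrile through a Meisenheimer intermediate; the bond forms at oxygen, so the carbinol configuration is retained. A nitrile is used as the activating group because, unlike an aldehyde, it cannot accept hydride from the secondary alkoxide.

Step 12
Reactants: 22 2-{[(1S,2R,3S,6R)-2-[3-(TBSO)propyl]-2,6-dimethyl-3-[2-(TESO)propan-2-yl]cyclohexyl]oxy}-4-methoxy-3,5-dimethylbenzonitrile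
Product: 24 2-{[(1S,2R,3S,6R)-2-[3-(TBSO)propyl]-2,6-dimethyl-3-[2-(TESO)propan-2-yl]cyclohexyl]oxy}-4-methoxy-3,5-dimethylbenzaldehyde, via aluminium aldimine 23 (not isolated)
Conditions: iBu2AlH (1.5 equiv), toluene, −78 → −40 °C; then aq. potassium sodium tartrate, 23 °C
Reagents that add atoms: water, O
Why: Partial reduction of a nitrile; one hydride adds to give the N-aluminio aldimine, which is stable at low temperature and is hydrolysed to the aldehyde on work-up. The silyl ethers are not affected.

Step 13
Reactants: 24 2-{[(1S,2R,3S,6R)-2-[3-(TBSO)propyl]-2,6-dimethyl-3-[2-(TESO)propan-2-yl]cyclohexyl]oxy}-4-methoxy-3,5-dimethylbenzaldehyde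
Product: 25 (E)-N'-tosylhydrazone of aldehyde 24
Conditions: TsNHNH2 (1.1 equiv), THF–MeOH, 23 °C
Reagents that add atoms: 4-methylbenzenesulfonohydrazide, Cc1ccc(cc1)S(=O)(=O)NN
Why: Condensation of an aryl aldehyde with a sulfonyl hydrazide; it needs no acid, so the silyl ethers are safe.

Step 14
Reactants: 25 (E)-N'-tosylhydrazone of aldehyde 24
Product: 28 tert-butyl(dimethyl){3-[(2S,2'R,3'S,6'R)-6-methoxy-2',5,6',7-tetramethyl-3'-[2-(TESO)propan-2-yl]-3H-spiro[1-benzofuran-2,1'-cyclohexan]-2'-yl]propoxy}silane, via sodium tosylhydrazonide 26 (not isolated), via aryldiazomethane 27 (not isolated)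
Conditions: NaH (1.1 equiv), THF, 0 → 23 °C; then Rh2(OAc)4 (2 mol%), BnEt3NCl (10 mol%), 1,4-dioxane (0.01 M), 70 °C
Reagents that add atoms: none
Why: Bamford–Stevens generation of the aryldiazomethane and rhodium-carbene insertion into the C–H bond α to the ether oxygen, a known route to 2,2-disubstituted 2,3-dihydrobenzofurans. The insertion is a concerted three-centre process with retention, so the new C–C bond takes the place of the hydrogen and the oxygen stays on its face; only this C–H bond can close a five-membered ring.

Step 15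
Reactants: 28 tert-butyl(dimethyl){3-[(2S,2'R,3'S,6'R)-6-methoxy-2',5,6',7-tetramethyl-3'-[2-(TESO)propan-2-yl]-3H-spiro[1-benzofuran-2,1'-cyclohexan]-2'-yl]propoxy}silane
Product: 29 tert-butyl(dimethyl){3-[(2S,2'R,3'S,6'R)-6-methoxy-2',5,6',7-tetramethyl-3'-[2-(TESO)propan-2-yl]-4,7-dihydro-3H-spiro[1-benzofuran-2,1'-cyclohexan]-2'-yl]propoxy}silane (both C7 epimers)
Conditions: Li (10 equiv), NH3(l), THF, t-BuOH (10 equiv), −78 → −33 °C; solid NH4Cl
Reagents that add atoms: none
Why: Birch reduction; the two alkoxy groups direct protonation to C7 between them and to C4 para to it, the only pair that leaves both oxygens on enol ether double bonds. The silyl ethers are inert to the dissolving metal.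

Step 16
Reactants: 29 tert-butyl(dimethyl){3-[(2S,2'R,3'S,6'R)-6-methoxy-2',5,6',7-tetramethyl-3'-[2-(TESO)propan-2-yl]-4,7-dihydro-3H-spiro[1-benzofuran-2,1'-cyclohexan]-2'-yl]propoxy}silane (both C7 epimers)
Product: 31 (2S,2'R,3'S,6'R)-6-bromo-2'-[3-(TBSO)propyl]-2',5,6',8-tetramethyl-3'-[2-(TESO)propan-2-yl]-4,8-dihydro-3H-spiro[cyclohepta[b]furan-2,1'-cyclohexan]-7-one (both C8 epimers), via dibromocyclopropane 30 (not isolated)
Conditions: CHBr3 (1.2 equiv), KOtBu (1.5 equiv), pentane–THF, −40 → 0 °C; then toluene, K2CO3, 80 °C
Reagents that add atoms: bromoform, BrC(Br)Br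
Why: Dibromocarbene cyclopropanation of the methyl enol ether, then thermal disrotatory opening of the 1-methoxy-gem-dibromocyclopropane with loss of bromide and O-demethylation of the oxocarbenium ion, the classical one-carbon expansion of Birch dienes to 2-bromocycloheptadienones. The ring-fused enol ether is shielded on both faces by the spiro cyclohexane, and the carbonyl appears at the former anisole carbon, which fixes the ketone and ether positions.

Step 17
Reactants: 31 (2S,2'R,3'S,6'R)-6-bromo-2'-[3-(TBSO)propyl]-2',5,6',8-tetramethyl-3'-[2-(TESO)propan-2-yl]-4,8-dihydro-3H-spiro[cyclohepta[b]furan-2,1'-cyclohexan]-7-one (both C8 epimers)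
Product: 32 (2S,2'R,3'S,6'R)-6-bromo-2'-[3-(TBSO)propyl]-2',5,6',8-tetramethyl-3'-[2-(TESO)propan-2-yl]-3H-spiro[cyclohepta[b]furan-2,1'-cyclohexan]-7-one
Conditions: DDQ (1.3 equiv), NaHCO3, benzene, 23 → 50 °C
Reagents that add atoms: none
Why: Quinone dehydrogenation; hydride abstraction from the doubly allylic C4 methylene gives a cation stabilised by the ring oxygen, and loss of the C8 proton gives the tropone. The C8 stereocentre of 31 disappears, and the bromine, which has no β-hydrogen pathway for elimination, should be retained.

Step 18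
Reactants: 32 (2S,2'R,3'S,6'R)-6-bromo-2'-[3-(TBSO)propyl]-2',5,6',8-tetramethyl-3'-[2-(TESO)propan-2-yl]-3H-spiro[cyclohepta[b]furan-2,1'-cyclohexan]-7-one
Product: 33 methyl (2S,2'R,3'S,6'R)-2'-[3-(TBSO)propyl]-2',5,6',8-tetramethyl-7-oxo-3'-[2-(TESO)propan-2-yl]-3,7-dihydrospiro[cyclohepta[b]furan-2,1'-cyclohexane]-6-carboxylate
Conditions: Pd(OAc)2 (10 mol%), Xantphos (12 mol%), CO (1 atm), MeOH (20 equiv), Et3N (3 equiv), DMF, 70 °C
Reagents that add atoms: carbon monoxide, [C-]#[O+]; methanol, CO
Why: Palladium-catalysed methoxycarbonylation; the C–Br bond of a 2-bromotropone behaves like that of an activated vinyl bromide toward zerovalent palladium, and CO insertion followed by methanolysis gives the ester.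

Step 19
Reactants: 33 methyl (2S,2'R,3'S,6'R)-2'-[3-(TBSO)propyl]-2',5,6',8-tetramethyl-7-oxo-3'-[2-(TESO)propan-2-yl]-3,7-dihydrospiro[cyclohepta[b]furan-2,1'-cyclohexane]-6-carboxylate
Product: 34 methyl (2S,2'R,3'S,6'R)-3'-(2-hydroxypropan-2-yl)-2'-(3-hydroxypropyl)-2',5,6',8-tetramethyl-7-oxo-3,7-dihydrospiro[cyclohepta[b]furan-2,1'-cyclohexane]-6-carboxylate
Conditions: HF·pyridine, pyridine, THF, 0 → 23 °C
Reagents that add atoms: none
Why: Fluoride-driven cleavage of both silyl ethers; the pyridine buffer keeps the medium too weakly acidic to ionise the tertiary alkyl–oxygen bond of the spiro ether or to touch the methyl ester.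

Step 20
Reactants: 34 methyl (2S,2'R,3'S,6'R)-3'-(2-hydroxypropan-2-yl)-2'-(3-hydroxypropyl)-2',5,6',8-tetramethyl-7-oxo-3,7-dihydrospiro[cyclohepta[b]furan-2,1'-cyclohexane]-6-carboxylate
Product: 35 3-[(2S,2'R,3'S,6'R)-3'-(2-hydroxypropan-2-yl)-6-(methoxycarbonyl)-2',5,6',8-tetramethyl-7-oxo-3,7-dihydrospiro[cyclohepta[b]furan-2,1'-cyclohexan]-2'-yl]propanoic acid
Conditions: TEMPO (20 mol%), PhI(OAc)2 (2.5 equiv), MeCN–pH 7 phosphate buffer (1:1), 23 °C
Reagents that add atoms: water, O
Why: Oxoammonium oxidation of the primary alcohol to the aldehyde, whose hydrate is oxidised on to the acid. The tertiary alcohol cannot be oxidised, and the electron-poor tropone and the methyl ester are not attacked under these near-neutral conditions.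

## Compound list

1 | 2-methylcyclohex-2-en-1-one | CC1=CCCCC1=O | starting material
2 | isopropenylmagnesium bromide | CC(=C)[Mg]Br | starting material
3 | tert-butyl acrylate | C=CC(=O)OC(C)(C)C | starting material
4 | bromomagnesium (3R)-2-methyl-3-(prop-1-en-2-yl)cyclohex-1-en-1-olate | CC1=C(O[Mg]Br)CCC[C@@H]1C(C)=C | intermediate
5 | tert-butyl 3-[(1R,6R)-1-methyl-2-oxo-6-(prop-1-en-2-yl)cyclohexyl]propanoate | O=C1CCC[C@H](C(C)=C)[C@@]1(C)CCC(=O)OC(C)(C)C | intermediate
6 | lithium (5R,6R)-6-(3-tert-butoxy-3-oxopropyl)-6-methyl-5-(prop-1-en-2-yl)cyclohex-1-en-1-olate | [Li+].[O-]C1=CCC[C@H](C(C)=C)[C@@]1(C)CCC(=O)OC(C)(C)C | intermediate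
7 | tert-butyl 3-[(1R,3RS,6R)-1,3-dimethyl-2-oxo-6-(prop-1-en-2-yl)cyclohexyl]propanoate (both C3 epimers) | O=C1C(C)CC[C@H](C(C)=C)[C@@]1(C)CCC(=O)OC(C)(C)C | intermediate
8 | potassium (5R,6R)-6-(3-tert-butoxy-3-oxopropyl)-2,6-dimethyl-5-(prop-1-en-2-yl)cyclohex-1-en-1-olate | [K+].[O-]C1=C(C)CC[C@H](C(C)=C)[C@@]1(C)CCC(=O)OC(C)(C)C | intermediate
9 | tert-butyl 3-[(1R,6R)-1,3-dimethyl-6-(prop-1-en-2-yl)-2-(trifluoromethylsulfonyloxy)cyclohex-2-en-1-yl]propanoate | FC(F)(F)S(=O)(=O)OC1=C(C)CC[C@H](C(C)=C)[C@@]1(C)CCC(=O)OC(C)(C)C | intermediate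
10 | tert-butyl 3-[(1R,6S)-6-(2-hydroxypropan-2-yl)-1,3-dimethyl-2-(trifluoromethylsulfonyloxy)cyclohex-2-en-1-yl]propanoate | FC(F)(F)S(=O)(=O)OC1=C(C)CC[C@H](C(C)(C)O)[C@@]1(C)CCC(=O)OC(C)(C)C | intermediate
11 | (5S,6R)-5-(2-hydroxypropan-2-yl)-6-(3-hydroxypropyl)-2,6-dimethylcyclohex-1-en-1-yl triflate | FC(F)(F)S(=O)(=O)OC1=C(C)CC[C@H](C(C)(C)O)[C@@]1(C)CCCO | intermediate
12 | (5S,6R)-6-[3-(TBSO)propyl]-5-(2-hydroxypropan-2-yl)-2,6-dimethylcyclohex-1-en-1-yl triflate | FC(F)(F)S(=O)(=O)OC1=C(C)CC[C@H](C(C)(C)O)[C@@]1(C)CCCO[Si](C)(C)C(C)(C)C | intermediate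
13 | (5S,6R)-6-[3-(TBSO)propyl]-2,6-dimethyl-5-[2-(TESO)propan-2-yl]cyclohex-1-en-1-yl triflate | FC(F)(F)S(=O)(=O)OC1=C(C)CC[C@H](C(C)(C)O[Si](CC)(CC)CC)[C@@]1(C)CCCO[Si](C)(C)C(C)(C)C | intermediate
14 | tert-butyl(dimethyl){3-[(1S,6S)-1,3-dimethyl-6-[2-(TESO)propan-2-yl]cyclohex-2-en-1-yl]propoxy}silane | C1=C(C)CC[C@H](C(C)(C)O[Si](CC)(CC)CC)[C@@]1(C)CCCO[Si](C)(C)C(C)(C)C | intermediate
15 | [(1S,2S,3S,6R)-2-[3-(TBSO)propyl]-2,6-dimethyl-3-[2-(TESO)propan-2-yl]cyclohexyl]borane | B[C@H]1[C@H](C)CC[C@H](C(C)(C)O[Si](CC)(CC)CC)[C@@]1(C)CCCO[Si](C)(C)C(C)(C)C | intermediate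
16 | (1S,2R,3S,6R)-2-[3-(TBSO)propyl]-2,6-dimethyl-3-[2-(TESO)propan-2-yl]cyclohexan-1-ol | O[C@H]1[C@H](C)CC[C@H](C(C)(C)O[Si](CC)(CC)CC)[C@@]1(C)CCCO[Si](C)(C)C(C)(C)C | intermediate
17 | 4-hydroxy-3,5-dimethylbenzonitrile | N#Cc1cc(C)c(O)c(C)c1 | starting material
18 | 4-methoxy-3,5-dimethylbenzonitrile | N#Cc1cc(C)c(OC)c(C)c1 | intermediate
19 | (6-cyano-3-methoxy-2,4-dimethylphenyl)magnesium chloride (LiCl complex) | N#Cc1cc(C)c(OC)c(C)c1[Mg]Cl | intermediate
20 | 2-fluoro-4-methoxy-3,5-dimethylbenzonitrile | N#Cc1cc(C)c(OC)c(C)c1F | intermediate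
21 | potassium (1S,2R,3S,6R)-2-[3-(TBSO)propyl]-2,6-dimethyl-3-[2-(TESO)propan-2-yl]cyclohexan-1-olate | [K+].[O-][C@H]1[C@H](C)CC[C@H](C(C)(C)O[Si](CC)(CC)CC)[C@@]1(C)CCCO[Si](C)(C)C(C)(C)C | intermediate
22 | 2-{[(1S,2R,3S,6R)-2-[3-(TBSO)propyl]-2,6-dimethyl-3-[2-(TESO)propan-2-yl]cyclohexyl]oxy}-4-methoxy-3,5-dimethylbenzonitrile | N#Cc1cc(C)c(OC)c(C)c1O[C@H]1[C@H](C)CC[C@H](C(C)(C)O[Si](CC)(CC)CC)[C@@]1(C)CCCO[Si](C)(C)C(C)(C)C | intermediate
23 | N-(diisobutylalumanyl)aldimine of aldehyde 24 | CC(C)C[Al](CC(C)C)N=Cc1cc(C)c(OC)c(C)c1O[C@H]1[C@H](C)CC[C@H](C(C)(C)O[Si](CC)(CC)CC)[C@@]1(C)CCCO[Si](C)(C)C(C)(C)C | intermediate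
24 | 2-{[(1S,2R,3S,6R)-2-[3-(TBSO)propyl]-2,6-dimethyl-3-[2-(TESO)propan-2-yl]cyclohexyl]oxy}-4-methoxy-3,5-dimethylbenzaldehyde | O=Cc1cc(C)c(OC)c(C)c1O[C@H]1[C@H](C)CC[C@H](C(C)(C)O[Si](CC)(CC)CC)[C@@]1(C)CCCO[Si](C)(C)C(C)(C)C | intermediate
25 | (E)-N'-tosylhydrazone of aldehyde 24 | Cc1ccc(cc1)S(=O)(=O)N/N=C/c1cc(C)c(OC)c(C)c1O[C@H]1[C@H](C)CC[C@H](C(C)(C)O[Si](CC)(CC)CC)[C@@]1(C)CCCO[Si](C)(C)C(C)(C)C | intermediate
26 | sodium salt of tosylhydrazone 25 | [Na+].Cc1ccc(cc1)S(=O)(=O)[N-]/N=C/c1cc(C)c(OC)c(C)c1O[C@H]1[C@H](C)CC[C@H](C(C)(C)O[Si](CC)(CC)CC)[C@@]1(C)CCCO[Si](C)(C)C(C)(C)C | intermediate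
27 | 1-(diazomethyl)-2-{[(1S,2R,3S,6R)-2-[3-(TBSO)propyl]-2,6-dimethyl-3-[2-(TESO)propan-2-yl]cyclohexyl]oxy}-4-methoxy-3,5-dimethylbenzene | [N-]=[N+]=Cc1cc(C)c(OC)c(C)c1O[C@H]1[C@H](C)CC[C@H](C(C)(C)O[Si](CC)(CC)CC)[C@@]1(C)CCCO[Si](C)(C)C(C)(C)C | intermediate
28 | tert-butyl(dimethyl){3-[(2S,2'R,3'S,6'R)-6-methoxy-2',5,6',7-tetramethyl-3'-[2-(TESO)propan-2-yl]-3H-spiro[1-benzofuran-2,1'-cyclohexan]-2'-yl]propoxy}silane | COc1c(C)cc2c(c1C)O[C@@]1(C2)[C@H](C)CC[C@H](C(C)(C)O[Si](CC)(CC)CC)[C@@]1(C)CCCO[Si](C)(C)C(C)(C)C | intermediate
29 | tert-butyl(dimethyl){3-[(2S,2'R,3'S,6'R)-6-methoxy-2',5,6',7-tetramethyl-3'-[2-(TESO)propan-2-yl]-4,7-dihydro-3H-spiro[1-benzofuran-2,1'-cyclohexan]-2'-yl]propoxy}silane (both C7 epimers) | COC1=C(C)CC2=C(C1C)O[C@@]1(C2)[C@H](C)CC[C@H](C(C)(C)O[Si](CC)(CC)CC)[C@@]1(C)CCCO[Si](C)(C)C(C)(C)C | intermediate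
30 | gem-dibromocyclopropane formed across the C5=C6 enol ether bond of 29 (C5 methyl and C6 methoxy at the ring fusion; diastereomer mixture) | COC1(C2(Br)Br)C(C)C3=C(CC12C)C[C@]4(O3)[C@H](C)CC[C@H](C(C)(C)O[Si](CC)(CC)CC)[C@@]4(C)CCCO[Si](C)(C)C(C)(C)C | intermediate
31 | (2S,2'R,3'S,6'R)-6-bromo-2'-[3-(TBSO)propyl]-2',5,6',8-tetramethyl-3'-[2-(TESO)propan-2-yl]-4,8-dihydro-3H-spiro[cyclohepta[b]furan-2,1'-cyclohexan]-7-one (both C8 epimers) | O=C1C(Br)=C(C)CC2=C(C1C)O[C@@]1(C2)[C@H](C)CC[C@H](C(C)(C)O[Si](CC)(CC)CC)[C@@]1(C)CCCO[Si](C)(C)C(C)(C)C | intermediate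
32 | (2S,2'R,3'S,6'R)-6-bromo-2'-[3-(TBSO)propyl]-2',5,6',8-tetramethyl-3'-[2-(TESO)propan-2-yl]-3H-spiro[cyclohepta[b]furan-2,1'-cyclohexan]-7-one | Brc1c(C)cc2c(c(C)c1=O)O[C@@]1(C2)[C@H](C)CC[C@H](C(C)(C)O[Si](CC)(CC)CC)[C@@]1(C)CCCO[Si](C)(C)C(C)(C)C | intermediate
33 | methyl (2S,2'R,3'S,6'R)-2'-[3-(TBSO)propyl]-2',5,6',8-tetramethyl-7-oxo-3'-[2-(TESO)propan-2-yl]-3,7-dihydrospiro[cyclohepta[b]furan-2,1'-cyclohexane]-6-carboxylate | COC(=O)c1c(C)cc2c(c(C)c1=O)O[C@@]1(C2)[C@H](C)CC[C@H](C(C)(C)O[Si](CC)(CC)CC)[C@@]1(C)CCCO[Si](C)(C)C(C)(C)C | intermediate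
34 | methyl (2S,2'R,3'S,6'R)-3'-(2-hydroxypropan-2-yl)-2'-(3-hydroxypropyl)-2',5,6',8-tetramethyl-7-oxo-3,7-dihydrospiro[cyclohepta[b]furan-2,1'-cyclohexane]-6-carboxylate | COC(=O)c1c(C)cc2c(c(C)c1=O)O[C@@]1(C2)[C@H](C)CC[C@H](C(C)(C)O)[C@@]1(C)CCCO | intermediate
35 | 3-[(2S,2'R,3'S,6'R)-3'-(2-hydroxypropan-2-yl)-6-(methoxycarbonyl)-2',5,6',8-tetramethyl-7-oxo-3,7-dihydrospiro[cyclohepta[b]furan-2,1'-cyclohexan]-2'-yl]propanoic acid (CNP0448476.4) | COC(=O)c1c(C)cc2c(c(C)c1=O)O[C@@]1(C2)[C@H](C)CC[C@H](C(C)(C)O)[C@@]1(C)CCC(=O)O | target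

## Step count and least certain steps

Total: 20 steps. Longest linear sequence: 18 steps (steps 1–8 and 11–20); steps 9 and 10 make the arene in a two-step branch.

**Step 1 (key step).** The most likely failure is over-reaction of the acrylate: the ester enolate formed by the first Michael addition adds to a second molecule of 3, or the hindered tetrasubstituted magnesium enolate reacts only at temperatures where it begins to equilibrate. An alkenyl Grignard reagent may also give some uncatalysed addition and lower the enantiomeric purity.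
Fallback: from 1 and 2 the copper-catalysed addition is run alone and quenched with a proton source to give (2RS,3S)-2-methyl-3-(prop-1-en-2-yl)cyclohexan-1-one F1. F1 is then treated with 3 under catalytic KOtBu in t-BuOH–THF. This thermodynamic Michael addition alkylates the more substituted α-carbon anti to the isopropenyl group and returns to the route at 5. The copper step then has to set only one stereocentre.

**Step 8.** Borane may add slowly at the alkene carbon next to the quaternary centre. Facial selectivity may also be poor if the ring populates the half-chair with the silyloxyisopropyl group axial, which would put the chain, not the methyl, over the alkene.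
Fallback: from 14, epoxidation with mCPBA (NaHCO3, CH2Cl2) on the face opposite the axial methyl gives the epoxide F2, with the oxirane oxygen cis to the silyloxypropyl chain. Isomerisation with Et2Al(TMP) in toluene gives (1S,2R,3S)-2-[3-(TBSO)propyl]-2-methyl-6-methylidene-3-[2-(TESO)propan-2-yl]cyclohexan-1-ol F3. Hydroxyl-directed hydrogenation with [Ir(cod)(PCy3)(py)]PF6 and H2 delivers hydrogen cis to the hydroxyl and returns to the route at 16. The C6 configuration is then set by the hydroxyl group and not by the approach of a borane.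

**Step 11.** The axial alkoxide, flanked by a quaternary and a tertiary carbon, may fail to reach the fluorine-bearing carbon, which itself lies between the nitrile and a methyl group. Slow substitution leaves time for addition of the alkoxide to the nitrile.
Fallback: from 18, the arylmagnesium 19 made as in step 10 is quenched with iodine to give 2-iodo-4-methoxy-3,5-dimethylbenzonitrile F4. Oxidation with mCPBA and TsOH in the presence of 1,3,5-trimethoxybenzene gives (6-cyano-3-methoxy-2,4-dimethylphenyl)(2,4,6-trimethoxyphenyl)iodonium tosylate F5. The alkoxide 21 (from 16) is arylated by F5 at 23 °C through ligand coupling at trivalent iodine, a reaction that tolerates tertiary alkoxides, and the route is rejoined at 22.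

**Step 14.** Intermolecular carbene coupling (azine or stilbene formation) may outrun insertion into the crowded methine C–H bond.
Fallback: from 24, irradiation (350 nm, benzene) should bring about hydrogen transfer from the ether methine to the excited aldehyde and closure of the biradical (Norrish–Yang type) to the 3-hydroxy-2,3-dihydrobenzofuran F6, the 3-hydroxy derivative of 28 as both C3 epimers. Ionic deoxygenation with Et3SiH and BF3·OEt2 at −78 °C then returns to the route at 28. This fallback gives up the guaranteed retention of the insertion: the spiro configuration would depend on the closure of a biradical.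

**Step 16.** The carbene may add to the ring-fused enol ether, or to both enol ethers, so that site selectivity is lost. The second enol ether may also be hydrolysed if acid is not excluded.
Fallback: from 29, the carbenoid from methyl dichloroacetate and NaOMe is bulkier and should discriminate more strongly between the two enol ethers. It gives the 1-chlorocyclopropane-1-carboxylate F7 (methyl ester, across C5=C6 of 29). Heating in toluene opens it with loss of chloromethane to methyl (2S,2'R,3'S,6'R)-2'-[3-(TBSO)propyl]-2',5,6',8-tetramethyl-7-oxo-3'-[2-(TESO)propan-2-yl]-3,4,7,8-tetrahydrospiro[cyclohepta[b]furan-2,1'-cyclohexane]-6-carboxylate F8. DDQ as in step 17 then returns to the route at 33. The ester carbon enters with the ring carbon, so bromine and the carbonylation of step 18 are no longer needed.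

## Further compounds

F1 | step 1 | (2RS,3S)-2-methyl-3-(prop-1-en-2-yl)cyclohexan-1-one | CC1C(=O)CCC[C@@H]1C(C)=C
F2 | step 8 | epoxide of 14 with the oxirane oxygen cis to the silyloxypropyl chain | O1[C@H]2[C@]1(C)CC[C@H](C(C)(C)O[Si](CC)(CC)CC)[C@@]2(C)CCCO[Si](C)(C)C(C)(C)C
F3 | step 8 | (1S,2R,3S)-2-[3-(TBSO)propyl]-2-methyl-6-methylidene-3-[2-(TESO)propan-2-yl]cyclohexan-1-ol | O[C@H]1C(=C)CC[C@H](C(C)(C)O[Si](CC)(CC)CC)[C@@]1(C)CCCO[Si](C)(C)C(C)(C)C
F4 | step 11 | 2-iodo-4-methoxy-3,5-dimethylbenzonitrile | N#Cc1cc(C)c(OC)c(C)c1I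
F5 | step 11 | (6-cyano-3-methoxy-2,4-dimethylphenyl)(2,4,6-trimethoxyphenyl)iodonium tosylate | N#Cc1cc(C)c(OC)c(C)c1[I+]c1c(OC)cc(OC)cc1OC.Cc1ccc(cc1)S(=O)(=O)[O-]
F6 | step 14 | 3-hydroxy derivative of 28 (both C3 epimers) | COc1c(C)cc2c(c1C)O[C@@]1(C2O)[C@H](C)CC[C@H](C(C)(C)O[Si](CC)(CC)CC)[C@@]1(C)CCCO[Si](C)(C)C(C)(C)C
F7 | step 16 | methyl 1-chlorocyclopropane-1-carboxylate formed across the C5=C6 enol ether bond of 29 (diastereomer mixture) | COC1(C2(Cl)C(=O)OC)C(C)C3=C(CC12C)C[C@]4(O3)[C@H](C)CC[C@H](C(C)(C)O[Si](CC)(CC)CC)[C@@]4(C)CCCO[Si](C)(C)C(C)(C)C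
F8 | step 16 | methyl (2S,2'R,3'S,6'R)-2'-[3-(TBSO)propyl]-2',5,6',8-tetramethyl-7-oxo-3'-[2-(TESO)propan-2-yl]-3,4,7,8-tetrahydrospiro[cyclohepta[b]furan-2,1'-cyclohexane]-6-carboxylate (both C8 epimers) | COC(=O)C1=C(C)CC2=C(C(C)C1=O)O[C@@]1(C2)[C@H](C)CC[C@H](C(C)(C)O[Si](CC)(CC)CC)[C@@]1(C)CCCO[Si](C)(C)C(C)(C)C
A1 | alternative 1 | dihydrofuran-fused cycloheptadiene from the rhodium-catalysed (5+2) step (mixture at the three new sp3 ring carbons) | COC(=O)C1C(O[Si](C)(C)C(C)(C)C)C(C)=C2O[C@@]3(CC2C=C1C)[C@H](C)CC[C@H](C(C)(C)O[Si](CC)(CC)CC)[C@@]3(C)CCC(=O)OC(C)(C)C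
A2 | alternative 2 | methyl 2,4-dibromo-3-oxopentanoate | COC(=O)C(Br)C(=O)C(C)Br
A3 | alternative 2 | oxa-bridged cycloheptenone adduct of the (4+3) step (mixture at the four new ring centres) | C[Si](C)(C)O[C@@]1(CC2=CC3(C)OC2C(C)C(=O)C3C(=O)OC)[C@H](C)CC[C@H](C(C)(C)O[Si](CC)(CC)CC)[C@@]1(C)CCC(=O)OC(C)(C)C
A4 | alternative 3 | triethylsilyl ether tert-butyl ester of the target | COC(=O)c1c(C)cc2c(c(C)c1=O)O[C@@]1(C2)[C@H](C)CC[C@H](C(C)(C)O[Si](CC)(CC)CC)[C@@]1(C)CCC(=O)OC(C)(C)C
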